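Minutes on one flask.

all flasks: free catalyst 0.05 mol%
- Saturday's: left-handed substrate 20 mM; right-handed substrate 20 mM; solid reagent 2.7 equiv; run made earlier
- Tuesday's: left-handed substrate 20 mM; right-handed substrate 20 mM; solid reagent 6 equiv; run made earlier
- Sunday's: left-handed substrate 10 mM; right-handed substrate 10 mM; solid reagent 4 equiv; run made earlier
- flask: left-handed substrate 20 mM; right-handed substrate 20 mM; solid reagent 4.00 equiv; time 1.0 h

| run | time / min | left-handed substrate / % | right-handed substrate / % |
|---|---|---|---|
| Saturday's | 6.00 | 49.5 | 48.8 |
| Saturday's | 8.00 | 49.3 | 49.8 |
| Saturday's | 12.0 | 48.0 | 47.4 |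
| Saturday's | 20.0 | 46.5 | 46.8 |
| Saturday's | 30.0 | 45.6 | 45.6 |
| Saturday's | 50.0 | 44.2 | 44.9 |
| Saturday's | 80.0 | 42.9 | 43.5 |
| Tuesday's | 10.0 | 47.9 | 48.7 |
| Tuesday's | 20.0 | 46.8 | 47.3 |
| Tuesday's | 30.0 | 45.7 | 46.6 |
| Tuesday's | 40.0 | 45.5 | 45.6 |
| Tuesday's | 50.0 | 44.7 | 44.1 |
| Tuesday's | 60.0 | 43.5 | 43.9 |
| Tuesday's | 80.0 | 43.1 | 42.5 |
| Sunday's | 6.00 | 50.0 | 49.4 |
| Sunday's | 20.0 | 48.0 | 47.9 |
| Sunday's | 30.0 | 47.2 | 47.2 |
| Sunday's | 50.0 | 46.8 | 45.9 |
| Sunday's | 80.0 | 46.9 | 46.5 |

(scatter of a reading: 0.5 percentage points)

1. part of the left-handed substrate and right-handed substrate charged together that has reacted at 1.0 h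
2. excess of left-handed product over right-handed product in the product at 1.0 h
3. excess of right-handed substrate over left-handed substrate among what is left of the two at 1.0 h

- free catalyst is single-handed; left-handed substrate and right-handed substrate are mirror images of each other, charged as a racemate, each of them at the stated concentration
- given per volume of solution although it is solid: solid reagent
- the analysis behind the earlier runs scatters by 0.5 percentage points, standard deviation
- steps under discussion: partner + free catalyst + left-handed substrate -> free catalyst + left-handed product; partner + free catalyst + right-handed substrate -> free catalyst + right-handed product; left-handed substrate <-> right-handed substrate; free catalyst -> spent catalyst A; solid reagent <-> partner; partner + free catalyst -> spent catalyst B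
- at the start none of the solid reagent is in solution
- an excess is the difference of the two amounts in percent of their sum
- an excess is below zero if the other one leads

The first chemist proposed following one molecule of free catalyst. At each fork it either takes partner and a substrate through to product or goes over to a spent form, so she wished to count how many rounds it completes. Tuesday's run had lost 12.6% of its substrates by 60.0 min. That part is counted on both substrates and the loading on one, so she doubled it and divided by 0.05 mol%, and called the resulting 504 the turnovers per catalyst charged, or turnover number.

The second chemist objected that this figure moves from run to run. Sunday's run, at 10 mM of left-handed substrate, 4 equiv of solid reagent and the same loading, gives 264 at 80.0 min, whereas Tuesday's, which differs in both of those charges, gives 576 at 80.0 min. He therefore agreed to carry it to this flask, which shares Tuesday's 20 mM of left-handed substrate and its loading.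

She added that the solid seems to matter little in these runs. By 80.0 min, Saturday's run with 2.7 equiv had lost 13.6% and Tuesday's with 6 equiv had lost 14.4%, and this flask's 4.00 equiv lies between them. Her reckoning for 1.0 h was thus 12.6% reacted. The two substrate columns show no steady lead, so she put the substrate excess near zero. No run reads product, so she offered no number for the product excess.

The forecast gave 12.5% (11.3% to 13.7%) for the part reacted, 50% (0% to 97%) for the product excess, called eP in its words, and 0.2% (−0.7% to 1%) for the substrate excess, remarking: “The runs contain no product data, so eP is essentially a guess”.

The flask gives 12.3% reacted, a product excess of 49.5% and a substrate excess of 0.0272%.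

    partner + free catalyst + left-handed substrate → free catalyst + left-handed product (k = 6610 /M²/s)
    partner + free catalyst + right-handed substrate → free catalyst + right-handed product (k = 2230 /M²/s)
    left-handed substrate ⇌ right-handed substrate (k = 0.0107 /s)
    free catalyst → spent catalyst A (k = 7.72 × 10⁻⁴ /s)
    solid reagent ⇌ partner, rate k5*(cs5 - [partner]) while solid is left; crystals form when [partner] > cs5 (solubility = 12.0 mM, k = 4.70 × 10⁻⁴ /s)
    partner + free catalyst → spent catalyst B (k = 0.0403 /M/s)

This flask made 490 turnovers per catalyst charged, close to the 504 carried from Tuesday's run. Held at 504, the neighbour with 0.02 mol% of free catalyst comes to 5.04% reacted. It actually gives 5.95%, or 595 turnovers, with [partner] at 8.85 mM against 7.84 mM in this flask at 1.00 h. The low solubility of partner, which also sets how fast it dissolves, is the main reason so little of this flask has reacted: the same run with that taken away reaches 56.1% instead of 12.3%.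

All runs come from a simulation from invented constants, noise included.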